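**Plan**

- Retr
osynthetic cuts, in order: C11=C12 (Wittig); the C6–O, C7–O and C8–O bonds (oxidation of a Δ7 alkene, then of the derived 7-ketone); C9–C11 (methylenation and hydroboration of a C9 ketone); C3–C4 of ring A (cation–vinylsilane closure); finally C10–C1 and C10–C20 (two enolate alkylations).
- Enabling feature: ring B of the target (C5 to C10, with the C17 methyl on C8) already exists in (R)-carvone. Its carbonyl is C9, its α′-CH2 is C10, its stereocentre is C5, and its isopropenyl group supplies C4 with both methyls. Ring A is therefore short of only C1–C3 and one bond, C3–C4.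
- Forward order: ring B is bought; C20 and a (Z)-γ-silylallyl arm (C1–C3) are placed on C10; ring A is closed by acid; C11 is added (drimenol); ring B is oxygenated at C8, C6 and C7; C12–C14 are joined last.
- Stereochemistry: C5 comes from (R)-carvone. C10 is set by alkylation anti to isopropenyl, which also fixes the trans ring fusion. C9 is set by α-face hydroboration, C8 and C6 by α-face oxidation opposite the axial methyls, and C7 by axial hydride attack.

Key step: step 5

Remark: positions follow drimane/labdane numbering (C17 = methyl on C8, C20 = methyl on C10, side chain C11–C14; α is the face opposite C20). 3-(Trimethylsilyl)prop-2-yn-1-ol, the C-silylated form of prop-2-yn-1-ol, is taken as a purchasable starting material.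

**Route**

Step 1
Reactants: 1 (R)-(−)-carvone
Product: 3 6-methylcarvone (C6 epimer mixture), via lithium dienolate 2 (not isolated)
Conditions: LiN(i-Pr)2, THF, −78 °C; MeI, −78 → 0 °C
Reagents that add atoms: iodomethane, CI; lithium diisopropylamide, [Li]N(C(C)C)C(C)C (lithium carried only in 2)
Why: Kinetic deprotonation of the enone by the hindered amide occurs at the α′-CH2 to give the cross-conjugated enolate 2, whose alkylation with MeI (enolate C-alkylation) should give 3 as a C6 epimer mixture that is of no consequence because this centre is re-enolised in step 4.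

Step 2
Reactants: 4 3-(trimethylsilyl)prop-2-yn-1-ol
Product: 5 (Z)-3-(trimethylsilyl)prop-2-en-1-ol
Conditions: H2 (1 atm), Ni(OAc)2·4H2O/NaBH4 (nickel boride made in situ), H2NCH2CH2NH2, EtOH, rt
Reagents that add atoms: none
Why: Alkyne semihydrogenation on amine-poisoned nickel boride adds both hydrogens syn, so the (Z)-vinylsilane should form without over-reduction or loss of silicon.

Step 3
Reactants: 5 (Z)-3-(trimethylsilyl)prop-2-en-1-ol
Product: 6 (Z)-(3-bromoprop-1-en-1-yl)trimethylsilane
Conditions: CBr4, PPh3, CH2Cl2, 0 °C
Reagents that add atoms: carbon tetrabromide, BrC(Br)(Br)Br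
Why: The Appel reaction replaces the primary allylic hydroxyl by bromide through SN2 displacement of an oxyphosphonium group under neutral conditions, so the (Z) geometry and the C–Si bond should be retained.

Step 4
Reactants: 3 6-methylcarvone (C6 epimer mixture); 6 (Z)-(3-bromoprop-1-en-1-yl)trimethylsilane
Product: 8 6-methyl-6-[(Z)-3-(trimethylsilyl)prop-2-en-1-yl]carvone (silylallyl trans to isopropenyl), via lithium enolate 7 (not isolated)
Conditions: LiN(i-Pr)2, THF, −78 → 0 °C; then 6, DMPU, −78 °C → rt
Reagents that add atoms: lithium diisopropylamide, [Li]N(C(C)C)C(C)C (lithium carried only in 7)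
Why: Enolate C-alkylation of the tetrasubstituted cross-conjugated enolate 7 by the reactive allylic bromide should occur on the ring face opposite the neighbouring isopropenyl group, which sets quaternary C10 with the silylallyl arm trans and the methyl cis to isopropenyl.

Step 5
Reactants: 8 6-methyl-6-[(Z)-3-(trimethylsilyl)prop-2-en-1-yl]carvone
Product: 9 11-nordrima-2,7-dien-9-one (trans-fused, 5α-H, 10β-CH3)
Conditions: CF3CO2H (5 equiv), CH2Cl2, −20 → 0 °C; NaHCO3 work-up
Reagents that add atoms: none
Why: The acid protonates the 1,1-disubstituted isopropenyl alkene in the Markovnikov sense to the tertiary C4 cation, which is attacked by the silicon-bearing carbon C3 of the vinylsilane to form C3–C4; the C2 cation so formed is stabilised by the β C–Si bond and loses the silyl group to trifluoroacetate, leaving the C2=C3 alkene (net ipso substitution of silicon). The closest known reaction type is the vinylsilane-terminated cation–olefin cyclisation in its endocyclic mode. Ring A closes 6-endo-trig with respect to the vinylsilane, through a chair-like arrangement in which the C4 and C1 arms are both equatorial on ring B. No new stereocentre arises: the trans ring fusion follows from the existing C5 and C10 centres, whose reacting arms are trans, and the (Z) geometry puts silicon pseudoaxial on C3 in the ring cation so that the C–Si bond overlaps with the empty orbital at C2. The step needs protonation of the isopropenyl group in preference to the vinylsilane and the enone, and attack at C3 instead of C2; the higher basicity of the 1,1-dialkyl alkene, the electron-poor enone, the quaternary C10 (which blocks aromatisation) and the β-silicon effect (attack at C2 would give a five-membered ring and an α-silyl cation) should secure this.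

Step 6
Reactants: 9 11-nordrima-2,7-dien-9-one
Product: 10 11-nordrim-7-en-9-one
Conditions: H2 (1–3 atm), RhCl(PPh3)3 (5 mol %), benzene/EtOH, rt
Reagents that add atoms: none
Why: Homogeneous hydrogenation with RhCl(PPh3)3 reduces accessible disubstituted alkenes far faster than trisubstituted conjugated ones (the selectivity that saturates only the isopropenyl group of carvone), so only C2=C3 should be reduced and no stereocentre is touched.

Step 7
Reactants: 10 11-nordrim-7-en-9-one
Product: 11 drima-7,9(11)-diene
Conditions: Ph3PCH3Br, KOtBu, toluene, rt (ylide); then 10, 90 °C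
Reagents that add atoms: methyltriphenylphosphonium bromide, C[P+](c1ccccc1)(c1ccccc1)c1ccccc1.[Br-]
Why: Wittig methylenation with Ph3P=CH2 at elevated temperature is the usual answer to hindered ketones that cannot enolise at the α-carbon (C10 is quaternary), and should turn the C9 carbonyl into the exocyclic C9=C11 alkene of the conjugated diene.

Step 8
Reactants: 11 drima-7,9(11)-diene
Product: 13 drimenol (drim-7-en-11-ol; 9α-H), via B-alkyl-9-BBN adduct 12 (not isolated)
Conditions: 9-BBN, THF, 0 → 60 °C; then NaOH, H2O2, H2O, 0 °C → rt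
Reagents that add atoms: hydrogen peroxide, OO; 9-borabicyclo[3.3.1]nonane, B1C2CCCC1CCC2 (carried only in 12)
Why: Hydroboration–oxidation with the bulky borane should engage only the 1,1-disubstituted exocyclic alkene, placing boron on terminal C11 and delivering hydrogen to C9 from the α face opposite the angular C20 methyl, so that oxidation with retention gives the 9α-H, 9β-CH2OH centre.

Step 9
Reactants: 13 drimenol
Product: 14 11-O-(tert-butyldimethylsilyl)drimenol
Conditions: TBSCl, imidazole, DMF, rt
Reagents that add atoms: tert-butyldimethylsilyl chloride, CC(C)(C)[Si](C)(C)Cl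
Why: Silyl ether formation masks the primary C11 hydroxyl with a group that should survive the oxidations, silylation, acylation and hydride reduction that follow and that can later be removed without touching an acetate.

Step 10
Reactants: 14 11-O-(tert-butyldimethylsilyl)drimenol
Product: 15 11-(tert-butyldimethylsilyloxy)-8α-hydroxydriman-7-one
Conditions: RuCl3 (1 mol %), KHSO5 (as 2KHSO5·KHSO4·K2SO4), NaHCO3, EtOAc/MeCN/H2O, rt
Reagents that add atoms: potassium peroxymonosulfate, [K+].[O-]S(=O)(=O)OO
Why: RuO4-catalysed ketohydroxylation adds the oxo-metal reagent across the trisubstituted C7=C8 bond by [3+2] cycloaddition from the α face, away from the axial C20 methyl (the face chosen in osmylation of drim-7-enes), and oxidation of the ruthenate ester at the secondary carbon should give the 7-ketone with the 8α-hydroxyl and 8β-methyl fixed.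

Step 11
Reactants: 15 11-(tert-butyldimethylsilyloxy)-8α-hydroxydriman-7-one
Product: 16 11-(tert-butyldimethylsilyloxy)-7,8α-bis(trimethylsilyloxy)drim-6-ene
Conditions: TMSOTf (3 equiv), Et3N (5 equiv), CH2Cl2, 0 °C → rt
Reagents that add atoms: trimethylsilyl trifluoromethanesulfonate, C[Si](C)(C)OS(=O)(=O)C(F)(F)F
Why: Soft enolisation with silyl triflate and amine can proceed only towards C6 because C8 is fully substituted, so the Δ6 silyl enol ether should form regiospecifically while the tertiary 8-hydroxyl is capped as its trimethylsilyl ether.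

Step 12
Reactants: 16 11-(tert-butyldimethylsilyloxy)-7,8α-bis(trimethylsilyloxy)drim-6-ene
Product: 19 11-(tert-butyldimethylsilyloxy)-6α,8α-dihydroxydriman-7-one, via silyloxy epoxide 17 (not isolated), via 6α-silyloxy ketone 18 (not isolated)
Conditions: mCPBA, NaHCO3, CH2Cl2, −20 → 0 °C; then citric acid, MeOH, rt
Reagents that add atoms: 3-chloroperoxybenzoic acid, OOC(=O)c1cccc(Cl)c1
Why: In this Rubottom oxidation the electron-rich enol ether is epoxidised from the α face, opposite the axial methyls on C4, C8 and C10, the silyloxy epoxide 17 opens with silyl shift to the equatorial 6α-silyloxy ketone 18 (also the more stable C6 epimer), and mild acidic methanolysis should remove both trimethylsilyl groups but not the primary TBS ether.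

Step 13
Reactants: 19 11-(tert-butyldimethylsilyloxy)-6α,8α-dihydroxydriman-7-one
Product: 20 6α-acetoxy-11-(tert-butyldimethylsilyloxy)-8α-hydroxydriman-7-one
Conditions: Ac2O, pyridine, DMAP (cat.), CH2Cl2, 0 °C → rt
Reagents that add atoms: acetic anhydride, CC(=O)OC(C)=O
Why: DMAP-catalysed O-acylation esterifies the secondary 6α-hydroxyl while the hindered tertiary 8α-hydroxyl should stay free, which fixes the acetate on O6 before any hydroxyl exists at C7.

Step 14
Reactants: 20 6α-acetoxy-11-(tert-butyldimethylsilyloxy)-8α-hydroxydriman-7-one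
Product: 21 6α-acetoxy-11-(tert-butyldimethylsilyloxy)drimane-7β,8α-diol
Conditions: NaBH4, CeCl3·7H2O, MeOH, −78 → −40 °C; AcOH quench
Reagents that add atoms: none
Why: In this Luche-type borohydride reduction the small hydride should attack C7 along the axial trajectory on the α face, which avoids eclipsing with the axial 8β-methyl and gives the equatorial 7β-alcohol, while the cold, cerium-buffered medium and acidic quench are chosen to suppress acetyl migration from O6 to O7.

Step 15
Reactants: 21 6α-acetoxy-11-(tert-butyldimethylsilyloxy)drimane-7β,8α-diol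
Product: 22 6α-acetoxydrimane-7β,8α,11-triol
Conditions: HF·pyridine, pyridine, THF, 0 °C → rt
Reagents that add atoms: none
Why: Fluoride-mediated desilylation in a buffered acidic medium cleaves the primary silyl ether, whereas the acetate, which could migrate or hydrolyse under basic fluoride, should remain on O6.

Step 16
Reactants: 22 6α-acetoxydrimane-7β,8α,11-triol
Product: 23 6α-acetoxy-7β,8α-dihydroxydriman-11-al
Conditions: TEMPO (cat.), PhI(OAc)2, CH2Cl2, rt
Reagents that add atoms: none
Why: Oxoammonium (TEMPO) oxidation is selective for a primary alcohol over hindered secondary and tertiary ones and stops at the aldehyde under neutral conditions, so the epimerisable C9 centre (equatorial, hence the stable epimer) and the acetate should be preserved.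

Step 17
Reactants: 23 6α-acetoxy-7β,8α-dihydroxydriman-11-al
Product: 24 (E)-4-(6α-acetoxy-7β,8α-dihydroxy-11-nordriman-9β-yl)but-3-en-2-one (target; = 6α-acetoxy-7β,8α-dihydroxy-14,15-dinorlabd-11(E)-en-13-one)
Conditions: Ph3P=CHC(O)CH3, toluene, 90 °C
Reagents that add atoms: 1-(triphenyl-λ5-phosphanylidene)propan-2-one, CC(=O)C=P(c1ccccc1)(c1ccccc1)c1ccccc1
Why: Wittig olefination with the ketone-stabilised ylide is weakly basic enough to tolerate the free diol, the acetate and the β-hydroxy aldehyde, and the reversible addition typical of stabilised ylides should give the (E)-enone and complete the C11–C14 chain.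

**Compound list**

1 | (R)-(−)-carvone | CC1=CC[C@H](CC1=O)C(C)=C | starting material
2 | lithium cross-conjugated dienolate of carvone (O–C=C towards the α′-carbon) | [Li]OC1=C[C@H](C(C)=C)CC=C1C | intermediate (not isolated)
3 | 6-methylcarvone, (5R)-2,6-dimethyl-5-(prop-1-en-2-yl)cyclohex-2-en-1-one, C6 epimer mixture | CC1=CC[C@@H](C(C)=C)C(C)C1=O | intermediate
4 | 3-(trimethylsilyl)prop-2-yn-1-ol | C[Si](C)(C)C#CCO | starting material
5 | (Z)-3-(trimethylsilyl)prop-2-en-1-ol | C[Si](C)(C)/C=C\CO | intermediate
6 | (Z)-(3-bromoprop-1-en-1-yl)trimethylsilane | C[Si](C)(C)/C=C\CBr | intermediate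
7 | lithium enolate of 3 (tetrasubstituted O–C=C(CH3)) | [Li]OC1=C(C)[C@H](C(C)=C)CC=C1C | intermediate (not isolated)
8 | 6-methyl-6-[(Z)-3-(trimethylsilyl)prop-2-en-1-yl]carvone; carvone stereocentre unchanged, silylallyl trans and methyl cis to isopropenyl | O=C1C(C)=CC[C@@H](C(C)=C)[C@]1(C)C/C=C\[Si](C)(C)C | intermediate
9 | 11-nordrima-2,7-dien-9-one (trans-fused, 5α-H, 10β-CH3) | O=C1C(C)=CC[C@H]2C(C)(C)C=CC[C@@]21C | intermediate
10 | 11-nordrim-7-en-9-one | O=C1C(C)=CC[C@H]2C(C)(C)CCC[C@@]21C | intermediate
11 | drima-7,9(11)-diene | C=C1C(C)=CC[C@H]2C(C)(C)CCC[C@@]21C | intermediate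
12 | B-(drim-7-en-11-yl)-9-borabicyclo[3.3.1]nonane | C(B1C2CCCC1CCC2)[C@H]3C(C)=CC[C@H]4C(C)(C)CCC[C@@]43C | intermediate (not isolated)
13 | drimenol (drim-7-en-11-ol, 9α-H) | OC[C@H]1C(C)=CC[C@H]2C(C)(C)CCC[C@@]21C | intermediate
14 | 11-O-(tert-butyldimethylsilyl)drimenol | CC(C)(C)[Si](C)(C)OC[C@H]1C(C)=CC[C@H]2C(C)(C)CCC[C@@]21C | intermediate
15 | 11-(tert-butyldimethylsilyloxy)-8α-hydroxydriman-7-one | CC(C)(C)[Si](C)(C)OC[C@H]1[C@](C)(O)C(=O)C[C@H]2C(C)(C)CCC[C@@]21C | intermediate
16 | 11-(tert-butyldimethylsilyloxy)-7,8α-bis(trimethylsilyloxy)drim-6-ene | CC(C)(C)[Si](C)(C)OC[C@H]1[C@](C)(O[Si](C)(C)C)C(O[Si](C)(C)C)=C[C@H]2C(C)(C)CCC[C@@]21C | intermediate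
17 | 6α,7α-epoxy-11-(tert-butyldimethylsilyloxy)-7β,8α-bis(trimethylsilyloxy)drimane | CC(C)(C)[Si](C)(C)OC[C@H]1[C@](C)(O[Si](C)(C)C)[C@]3(O[Si](C)(C)C)O[C@@H]3[C@H]2C(C)(C)CCC[C@@]21C | intermediate (not isolated)
18 | 11-(tert-butyldimethylsilyloxy)-6α,8α-bis(trimethylsilyloxy)driman-7-one | CC(C)(C)[Si](C)(C)OC[C@H]1[C@](C)(O[Si](C)(C)C)C(=O)[C@H](O[Si](C)(C)C)[C@H]2C(C)(C)CCC[C@@]21C | intermediate (not isolated)
19 | 11-(tert-butyldimethylsilyloxy)-6α,8α-dihydroxydriman-7-one | CC(C)(C)[Si](C)(C)OC[C@H]1[C@](C)(O)C(=O)[C@H](O)[C@H]2C(C)(C)CCC[C@@]21C | intermediate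
20 | 6α-acetoxy-11-(tert-butyldimethylsilyloxy)-8α-hydroxydriman-7-one | CC(C)(C)[Si](C)(C)OC[C@H]1[C@](C)(O)C(=O)[C@H](OC(C)=O)[C@H]2C(C)(C)CCC[C@@]21C | intermediate
21 | 6α-acetoxy-11-(tert-butyldimethylsilyloxy)drimane-7β,8α-diol | CC(C)(C)[Si](C)(C)OC[C@H]1[C@](C)(O)[C@@H](O)[C@H](OC(C)=O)[C@H]2C(C)(C)CCC[C@@]21C | intermediate
22 | 6α-acetoxydrimane-7β,8α,11-triol | OC[C@H]1[C@](C)(O)[C@@H](O)[C@H](OC(C)=O)[C@H]2C(C)(C)CCC[C@@]21C | intermediate
23 | 6α-acetoxy-7β,8α-dihydroxydriman-11-al | O=C[C@H]1[C@](C)(O)[C@@H](O)[C@H](OC(C)=O)[C@H]2C(C)(C)CCC[C@@]21C | intermediate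
24 | (E)-4-(6α-acetoxy-7β,8α-dihydroxy-11-nordriman-9β-yl)but-3-en-2-one | CC(=O)/C=C/[C@H]1[C@](C)(O)[C@@H](O)[C@H](OC(C)=O)[C@H]2C(C)(C)CCC[C@@]21C | target

**Step count and risks**

Total: 17 steps. Longest linear sequence: 16 steps (steps 2, 3 and 4–17, from 3-(trimethylsilyl)prop-2-yn-1-ol, which passes through bromide 6). The branch from (R)-carvone (steps 1 and 4–17) runs to 15 steps.

Steps most likely to fail:

1. Step 5 (ring A closure). The vinylsilane may be protodesilylated before it meets the cation. Alternatively, the C4 cation may drain by proton loss towards C5 (isopropylidene formation, which would also erode the C5 centre) faster than it is captured. The fallback sets out from 3 and returns at 10, so steps 5 and 6 are bypassed. Enolate 7 is alkylated with allyl bromide to 6-allyl-6-methylcarvone F1 (allyl anti to isopropenyl). Formolysis (HCO2H, rt) lets the plain terminal alkene capture the C4 cation at C3, the secondary C2 cation being trapped by solvent to give 2-formyloxy-11-nordrim-7-en-9-one F2 (C2 epimers). Methanolysis (K2CO3, MeOH) gives the 2-hydroxy ketone F3, and PhOC(S)Cl/pyridine/DMAP gives the phenyl thionocarbonate F4. Barton–McCombie deoxygenation (Bu3SnH, AIBN, toluene, 100 °C) then removes the C2 oxygen and gives 10.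

2. Step 7 (methylenation of the hindered enone). Ylide addition to the C9 carbonyl, flanked by quaternary C10 and the substituted alkene carbon C8, may be too slow, so that the ylide acts as a base at the γ-position (C6) and the enone is returned. The fallback sets out from 10 and returns at 11 by a two-stage Peterson olefination. The weakly basic, strongly nucleophilic reagent from Me3SiCH2Li and CeCl3 (THF, −78 °C) adds to the carbonyl to give 9-hydroxy-9-[(trimethylsilyl)methyl]-11-nordrim-7-ene F5. KH in THF then triggers syn-elimination of silanolate, which can only occur towards the silylmethyl carbon, to give diene 11.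

3. Step 17 (olefination of the hindered β-hydroxy aldehyde). Slow addition of the stabilised ylide at the neopentyl-like aldehyde may allow β-elimination of the C8 hydroxyl, epimerisation at C9 or thermal acetyl migration to compete. The fallback sets out from 23 and returns at 24. Zinc-mediated alkynylation with propyne (Zn(OTf)2, Et3N, toluene, rt) adds a small nucleophile to the aldehyde and gives the propargylic alcohol 1-(6α-acetoxy-7β,8α-dihydroxy-11-nordriman-9β-yl)but-2-yn-1-ol F6 (C11 epimers). A Meyer–Schuster rearrangement (MoO2(acac)2, AuCl(PPh3), AgOTf, each catalytic, toluene, rt) then transposes the oxygen to C13 and gives the (E)-enone 24.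

**Further compounds**

F1 | step 5 | 6-allyl-6-methylcarvone (allyl trans to isopropenyl) | O=C1C(C)=CC[C@@H](C(C)=C)[C@]1(C)CC=C
F2 | step 5 | 2-formyloxy-11-nordrim-7-en-9-one (C2 epimers) | O=C1C(C)=CC[C@H]2C(C)(C)CC(OC=O)C[C@@]21C
F3 | step 5 | 2-hydroxy-11-nordrim-7-en-9-one (C2 epimers) | O=C1C(C)=CC[C@H]2C(C)(C)CC(O)C[C@@]21C
F4 | step 5 | 2-(phenoxythiocarbonyloxy)-11-nordrim-7-en-9-one (C2 epimers) | O=C1C(C)=CC[C@H]2C(C)(C)CC(OC(=S)Oc3ccccc3)C[C@@]21C
F5 | step 7 | 9-hydroxy-9-[(trimethylsilyl)methyl]-11-nordrim-7-ene (C9 configuration immaterial) | C[Si](C)(C)CC1(O)C(C)=CC[C@H]2C(C)(C)CCC[C@@]21C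
F6 | step 17 | 1-(6α-acetoxy-7β,8α-dihydroxy-11-nordriman-9β-yl)but-2-yn-1-ol (C11 epimers) | CC#CC(O)[C@H]1[C@](C)(O)[C@@H](O)[C@H](OC(C)=O)[C@H]2C(C)(C)CCC[C@@]21C
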